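**Retrosynthetic overview**
1. Target 5 ⇐ 1β-iodo lactone 4 by radical reduction of C1–I to C1–H (last step).
2. 4 ⇐ ring-opened 1(10)-ene diol dicarboxylate 3 by iodolactonisation, which rebuilds the 19,10-γ-lactone and the C10 stereocentre.
3. 3 ⇐ iso-gibberellic acid 2 by saponification of the 19→2α lactone, which frees the 2α-OH with retention.
4. 2 ⇐ gibberellic acid 1: the key C2–O bond comes from a suprafacial 1,3-transposition of the allylic lactone (net [3,3] acyloxy shift from C10 to C2).
5. Ring order: rings A to D and eight of the nine stereocentres are bought in 1 (C10 is erased and reset, C2 is new); the lactone ring is moved from C10 to C2, opened, then re-formed on C10.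

**Assumption:** the SMILES is read as the 2α,3β,13-triol with the natural 19,10-lactone and the natural configuration at every other centre (the C2 epimer of the natural 2β,3β,13-trihydroxy gibberellin; α/β as used for gibberellins, with the 3-OH of gibberellic acid β). Fermentation-grade gibberellic acid is taken as the cheap commercial chiral starting material.

**Step 1**
Reactants: 1 gibberellic acid
Product: 2 iso-gibberellic acid (19→2α-lactone of the 1(10)-ene-3β,13-diol-7-acid)
Conditions: 0.05 M aq NaOH (2.5 equiv), 20 °C, stopped when 1 is consumed (about 2 h); then 1 M HCl to pH 3, 0 °C, EtOAc extraction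
Reagents that add atoms: none
Why: Allylic lactone 1,3-transposition, formally a suprafacial [3,3] acyloxy shift that in alkali runs stepwise (the 3β-alkoxide closes a 2β,3β-epoxide by anti SN2′ expulsion of the C10 carboxylate, which then reopens the vinyl epoxide at C2 from the α-face), so the new C2–O bond is α, the 3-OH stays β, and the more substituted 1(10)-alkene drives the reaction forward.

**Step 2**
Reactants: 2 iso-gibberellic acid
Product: 4 1β-iodo-2α-hydroxy-1,2-dihydrogibberellic acid, via ring-opened disodium dicarboxylate 3 (not isolated)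
Conditions: 2 M aq NaOH (5 equiv), 20 °C, 3 h; then 0 °C, 2 M HCl to pH 8.5, NaHCO3 (3 equiv), I2 (1.3 equiv), THF–H2O, dark, 0 °C, 2 h; aq Na2S2O3; HCl to pH 3, EtOAc
Reagents that add atoms: sodium hydroxide [Na+].[OH-]; iodine II
Why: Saponification by acyl–oxygen cleavage leaves the C2–O bond (2α-OH) untouched, and iodolactonisation then closes the five-membered lactone at the tertiary C10 (5-exo, Markovnikov, anti addition); the C4α carboxylate can reach C10 only from the α-face, which restores the natural C10 configuration and places iodine 1β.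

**Step 3**
Reactants: 4 1β-iodo-2α-hydroxy-1,2-dihydrogibberellic acid
Product: 5 2α-hydroxy-1,2-dihydrogibberellic acid (the target)
Conditions: Bu3SnH (3 equiv), AIBN (0.1 equiv), 1,4-dioxane, 80 °C, 2 h; then aq NaHCO3/hexane partition, HCl to pH 3, EtOAc
Reagents that add atoms: none
Why: Radical-chain dehalogenation (tin hydride reduction): the secondary C1 radical takes hydrogen from Bu3SnH faster than it can fragment or add to the 16-methylene, C1 becomes CH2 with no new stereocentre, and the lactone, the acid and the three hydroxyls are inert.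

**Compound list**
1 | gibberellic acid: 3β,13-dihydroxy-1,16-diene, 19,10α-lactone, 7-carboxylic acid | C=C1C[C@]23C[C@@]1(O)CC[C@H]2[C@@]12C=C[C@H](O)[C@@](C)(C(=O)O1)[C@H]2[C@@H]3C(=O)O | starting material
2 | iso-gibberellic acid: 3β,13-dihydroxy-1(10),16-diene-7,19-dioic acid 19→2α-lactone, other centres as in 1 | C=C1C[C@]23C[C@@]1(O)CC[C@H]2C1=C[C@@H]4[C@H](O)[C@@](C)(C(=O)O4)[C@H]1[C@@H]3C(=O)O | intermediate
3 | disodium 2α,3β,13-trihydroxy-1(10),16-diene-7,19-dioate (ring-opened dicarboxylate, kept in solution, not isolated) | C=C1C[C@]23C[C@@]1(O)CC[C@H]2C1=C[C@@H](O)[C@H](O)[C@@](C)(C(=O)[O-])[C@H]1[C@@H]3C(=O)[O-].[Na+].[Na+] | intermediate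
4 | 1β-iodo-2α-hydroxy-1,2-dihydrogibberellic acid: 1β-iodo-2α,3β,13-trihydroxy-16-ene, 19,10α-lactone, 7-carboxylic acid | C=C1C[C@]23C[C@@]1(O)CC[C@H]2[C@@]12[C@H](I)[C@@H](O)[C@H](O)[C@@](C)(C(=O)O1)[C@H]2[C@@H]3C(=O)O | intermediate
5 | 2α-hydroxy-1,2-dihydrogibberellic acid: 2α,3β,13-trihydroxy-16-ene, 19,10α-lactone, 7-carboxylic acid | C=C1C[C@]23C[C@@]1(O)CC[C@H]2[C@@]12C[C@@H](O)[C@H](O)[C@@](C)(C(=O)O1)[C@H]2[C@@H]3C(=O)O | target

**Total step count:** 3
**Longest linear sequence:** 3 steps (1 → 2 → 4 → 5)

**Steps most likely to fail, with fallbacks**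

Step 2 (highest risk). The C7 carboxylate can compete for the iodonium ion from the β-face and give a 7,10-lactone. Iodine can also attack the 16-methylene, and 4 can close to the 1α,2α-epoxide if the mixture is left basic. The fallback blocks the C7 acid; it sets out from 2 and comes back to the route at 5. TMSCHN2 in MeOH–PhMe at 0 °C gives iso-gibberellic acid methyl ester F1. Then 0.5 M NaOH in THF–H2O at 20 °C opens only the strained bridging lactone, since the hindered C7 ester saponifies far more slowly, and gives the sodium 19-carboxylate 7-methyl ester F2, kept in solution. NaHCO3/I2 at 0 °C gives 1β-iodo-2α-hydroxy-1,2-dihydrogibberellic acid methyl ester F3, with only one carboxylate available for ring closure. Bu3SnH/AIBN in PhH at 80 °C gives 2α-hydroxy-1,2-dihydrogibberellic acid methyl ester F4. LiSPr in HMPA at 20 °C (SN2 O-demethylation, lactone untouched), then acid, gives 5.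

Step 3. The free acid and triol may consume tin hydride as a tin carboxylate, dissolve poorly in radical solvents, and make tin removal from the polar product difficult. The fallback masks every protic group; it sets out from 4 and comes back to the route at 5. N,O-bis(trimethylsilyl)acetamide with catalytic TMSCl in MeCN at 50 °C gives the tetrakis(trimethylsilyl) derivative of 4 F5 (7-TMS ester, 2,3,13-tris-TMS ether). Bu3SnH/AIBN in PhH at 80 °C gives the tetrakis(trimethylsilyl) derivative of the target F6, which is purified as a non-polar compound. Citric acid in MeOH at 20 °C removes all silyl groups and gives 5.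

Step 1. The transposition itself is reliable; the risk is in isolation. Compound 2 is a water-soluble allylic lactone and is partly ring-opened in the alkaline medium. The fallback drops the isolation and telescopes the sequence; it sets out from 1 and comes back to the route at 4. Compound 1 is dissolved directly in 2 M NaOH (5 equiv, 20 °C, 4 h), where transposition to 2 and ring-opening to 3 follow one another in the same flask. The solution is then buffered with NaHCO3 and treated with I2 as in step 2, which gives 4. It makes no compound that the list does not already hold (F0).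

**Further compounds**
F1 | step 2 | iso-gibberellic acid methyl ester | C=C1C[C@]23C[C@@]1(O)CC[C@H]2C1=C[C@@H]4[C@H](O)[C@@](C)(C(=O)O4)[C@H]1[C@@H]3C(=O)OC
F2 | step 2 | sodium 2α,3β,13-trihydroxy-7-methoxycarbonyl-1(10),16-dien-19-oate (ring-opened, not isolated) | C=C1C[C@]23C[C@@]1(O)CC[C@H]2C1=C[C@@H](O)[C@H](O)[C@@](C)(C(=O)[O-])[C@H]1[C@@H]3C(=O)OC.[Na+]
F3 | step 2 | 1β-iodo-2α-hydroxy-1,2-dihydrogibberellic acid methyl ester | C=C1C[C@]23C[C@@]1(O)CC[C@H]2[C@@]12[C@H](I)[C@@H](O)[C@H](O)[C@@](C)(C(=O)O1)[C@H]2[C@@H]3C(=O)OC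
F4 | step 2 | 2α-hydroxy-1,2-dihydrogibberellic acid methyl ester | C=C1C[C@]23C[C@@]1(O)CC[C@H]2[C@@]12C[C@@H](O)[C@H](O)[C@@](C)(C(=O)O1)[C@H]2[C@@H]3C(=O)OC
F5 | step 3 | 1β-iodo-2α-hydroxy-1,2-dihydrogibberellic acid tetrakis(trimethylsilyl) derivative (7-TMS ester, 2,3,13-tris-TMS ether) | C=C1C[C@]23C[C@@]1(O[Si](C)(C)C)CC[C@H]2[C@@]12[C@H](I)[C@@H](O[Si](C)(C)C)[C@H](O[Si](C)(C)C)[C@@](C)(C(=O)O1)[C@H]2[C@@H]3C(=O)O[Si](C)(C)C
F6 | step 3 | 2α-hydroxy-1,2-dihydrogibberellic acid tetrakis(trimethylsilyl) derivative (7-TMS ester, 2,3,13-tris-TMS ether) | C=C1C[C@]23C[C@@]1(O[Si](C)(C)C)CC[C@H]2[C@@]12C[C@@H](O[Si](C)(C)C)[C@H](O[Si](C)(C)C)[C@@](C)(C(=O)O1)[C@H]2[C@@H]3C(=O)O[Si](C)(C)C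
F0 | step 1 | none | none
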